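**Retrosynthetic overview**
1. Target ⇐ cleavage of two silyl ethers ⇐ silylated dimer. The C3–C13' bond between the two ten-membered units is cut to two molecules of one monomer, joined by a visible-light dehydroxylative allyl-radical/Giese coupling that also sets C3 and C11'.
2. Monomer ten-membered ring ⇐ C3–C4 bond by Nozaki–Hiyama–Kishi closure of a Z-alkenyl iodide onto a C3 aldehyde (sets the C3 carbinol).
3. Seco chain ⇐ C7–C8 bond by zinc Barbier allylation of a Z-enal (from neryl acetate) with a 5-substituted 3-(bromomethyl)butenolide. This unveils the α-methylene lactone and sets C7 and C8 from C6.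
4. Butenolide ⇐ (R)-5-(hydroxymethyl)butyrolactone, which supplies C6, the only bought stereocentre.
5. Ring order: γ-lactone (bought) → ten-membered carbocycle of each monomer → union of the two monomers.

Assumption: carbons carry germacrane-style numbers in every intermediate (C6 = lactone O–CH, C7 = ring-fusion CH, C8 = the other carbinol CH, C3 = the carbon between C2H2 and C4(CH3)=C5H, C11/C12/C13 = lactone α-carbon/carbonyl/exocyclic CH2; unit A carries the methylene lactone, unit B with primed numbers keeps the C3 hydroxyl), and the starting lactone, made on scale from D-glutamic acid, is bought.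

Step 1
Reactants: 1 (R)-5-(hydroxymethyl)dihydrofuran-2(3H)-one
Product: 2 (R)-5-oxotetrahydrofuran-2-carbaldehyde
Conditions: Dess–Martin periodinane, CH2Cl2, 0 °C to rt; filtered and used crude
Reagents that add atoms: none
Why: Dess–Martin oxidation of the primary alcohol under neutral conditions gives the α-acyloxy aldehyde without epimerizing the bought C6 centre, and no new stereocentre is formed.

Step 2
Reactants: 2 (R)-5-oxotetrahydrofuran-2-carbaldehyde
Product: 3 (R)-5-[(Z)-2-iodoprop-1-en-1-yl]dihydrofuran-2(3H)-one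
Conditions: EtPPh3I, n-BuLi, THF, 0 °C; I2, −78 °C; NaN(SiMe3)2, −20 °C; then 2, −78 to −20 °C
Reagents that add atoms: ethyltriphenylphosphonium iodide CC[P+](c1ccccc1)(c1ccccc1)c1ccccc1.[I-]; iodine II
Why: Stork–Zhao-type Wittig olefination with the α-iodo ylide gives the Z alkenyl iodide (iodine cis to C6) under kinetic control at low temperature, where the aldehyde reacts far faster than the lactone and C6 is not touched.

Step 3
Reactants: 3 (R)-5-[(Z)-2-iodoprop-1-en-1-yl]dihydrofuran-2(3H)-one
Product: 4 (5R)-5-[(Z)-2-iodoprop-1-en-1-yl]-3-(phenylselanyl)dihydrofuran-2(3H)-one (C11 epimers)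
Conditions: LiN(iPr)2, THF, −78 °C; PhSeCl (inverse addition)
Reagents that add atoms: benzeneselenenyl chloride Cl[Se]c1ccccc1
Why: Kinetic lactone enolate formation and electrophilic selenenylation functionalize C11, and the new C11 centre may be an epimer mixture because it is destroyed in the next step.

Step 4
Reactants: 4 (5R)-5-[(Z)-2-iodoprop-1-en-1-yl]-3-(phenylselanyl)dihydrofuran-2(3H)-one
Product: 7 (R)-3-(hydroxymethyl)-5-[(Z)-2-iodoprop-1-en-1-yl]furan-2(5H)-one, via seleno aldol adduct 5 (not isolated), via selenoxide 6 (not isolated)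
Conditions: LiN(iPr)2, THF, −78 °C; CH2O (gas); AcOH; then H2O2 (2.2 equiv), pyridine, CH2Cl2, 0 °C to rt
Reagents that add atoms: formaldehyde C=O
Why: Aldol addition of the selenium-stabilized enolate to formaldehyde, then selenoxide syn-elimination, which runs away from the oxygen-bearing carbon toward C7, gives the endocyclic butenolide under non-basic conditions that leave C6 intact.

Step 5
Reactants: 7 (R)-3-(hydroxymethyl)-5-[(Z)-2-iodoprop-1-en-1-yl]furan-2(5H)-one
Product: 8 (R)-3-(bromomethyl)-5-[(Z)-2-iodoprop-1-en-1-yl]furan-2(5H)-one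
Conditions: CBr4, PPh3, CH2Cl2, −20 to 0 °C
Reagents that add atoms: carbon tetrabromide BrC(Br)(Br)Br
Why: Appel bromination converts the primary allylic alcohol into the bromide by SN2 at an achiral carbon under neutral conditions that do not deprotonate the C6–H.

Step 6
Reactants: 9 neryl acetate
Product: 11 (Z)-6,6-dimethoxy-3-methylhex-2-en-1-yl acetate, via aldehyde acetate 10 (not isolated)
Conditions: O3, CH2Cl2/MeOH, −78 °C; TsOH·H2O (cat.), rt; NaHCO3, Me2S
Reagents that add atoms: methanol CO
Why: Chemoselective ozonolysis of the electron-rich remote alkene (the allylic acetate deactivates the other one), then Schreiber-type in situ acetalization and reductive work-up, leaves the Z alkene untouched and forms no stereocentre.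

Step 7
Reactants: 11 (Z)-6,6-dimethoxy-3-methylhex-2-en-1-yl acetate
Product: 12 (Z)-6,6-dimethoxy-3-methylhex-2-en-1-ol
Conditions: K2CO3 (cat.), MeOH, 0 °C
Reagents that add atoms: none
Why: Base-catalysed transesterification removes the acetate while the acetal and the Z alkene are stable to mild base.

Step 8
Reactants: 12 (Z)-6,6-dimethoxy-3-methylhex-2-en-1-ol
Product: 13 (Z)-6,6-dimethoxy-3-methylhex-2-enal
Conditions: MnO2, CH2Cl2, rt
Reagents that add atoms: none
Why: MnO2 oxidation of the allylic alcohol gives the enal with retention of the Z geometry, as in the nerol to neral oxidation.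

Step 9
Reactants: 8 (R)-3-(bromomethyl)-5-[(Z)-2-iodoprop-1-en-1-yl]furan-2(5H)-one; 13 (Z)-6,6-dimethoxy-3-methylhex-2-enal
Product: 14 (4S,5R)-4-[(1R,2Z)-1-hydroxy-6,6-dimethoxy-3-methylhex-2-en-1-yl]-5-[(Z)-2-iodoprop-1-en-1-yl]-3-methylidenedihydrofuran-2(3H)-one
Conditions: Zn dust, THF/sat. aq NH4Cl, 0 °C, short reaction time
Reagents that add atoms: none
Why: Zinc Barbier allylation through a closed chair transition state, in which the allylzinc from 8 attacks the enal 1,2 through its γ-carbon C7 on the face anti to the C6 side chain (6,7-trans lactone) and its ring-locked E-type geometry with the enal substituent equatorial gives the 7,8-anti carbinol (8R), while the transposed double bond becomes the α-methylene group.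

Step 10
Reactants: 14 (4S,5R)-4-[(1R,2Z)-1-hydroxy-6,6-dimethoxy-3-methylhex-2-en-1-yl]-5-[(Z)-2-iodoprop-1-en-1-yl]-3-methylidenedihydrofuran-2(3H)-one
Product: 17 (4R,5R)-5-[(Z)-2-iodoprop-1-en-1-yl]-3-methylidene-4-[(1R,2Z)-3-methyl-6-oxo-1-(triethylsilyloxy)hex-2-en-1-yl]dihydrofuran-2(3H)-one, via triethylsilyl ether acetal 15 (not isolated), via collidinium adduct 16 (not isolated)
Conditions: TESOTf (3.5 equiv), 2,4,6-collidine, CH2Cl2, 0 °C; then H2O
Reagents that add atoms: triethylsilyl trifluoromethanesulfonate CC[Si](CC)(CC)OS(=O)(=O)C(F)(F)F; water O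
Why: TESOTf with collidine silylates the C8 alcohol and, by the Fujioka–Kita acetal cleavage through a collidinium intermediate, releases the C3 aldehyde on aqueous work-up under non-acidic conditions that leave the lactone, the alkenyl iodide and all stereocentres untouched.

Step 11
Reactants: 17 (4R,5R)-5-[(Z)-2-iodoprop-1-en-1-yl]-3-methylidene-4-[(1R,2Z)-3-methyl-6-oxo-1-(triethylsilyloxy)hex-2-en-1-yl]dihydrofuran-2(3H)-one
Product: 18 (3S,4Z,6S,7R,8R,9Z)-3-hydroxy-8-(triethylsilyloxy)germacra-4,9,11(13)-trien-12,6-olide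
Conditions: CrCl2 (8 equiv), NiCl2 (2 mol %), degassed DMSO, rt, 2 mM, slow addition of 17
Reagents that add atoms: none
Why: Nozaki–Hiyama–Kishi macrocyclization, in which the alkenyl iodide becomes a trivalent alkenylchromium species that adds only to the aldehyde with retention of the Z geometry and closes a nearly strain-free (Z,Z)-cyclodeca-1,6-diene, is expected to place the aldehyde hydrogen in the alkene plane (least 1,3-allylic strain toward C6) and the chromium-bound oxygen on the exo face, cis to the C6 oxygen (3S).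

Step 12
Reactants: 18 (3S,4Z,6S,7R,8R,9Z)-3-hydroxy-8-(triethylsilyloxy)germacra-4,9,11(13)-trien-12,6-olide (two molecules: one radical donor and one acceptor)
Product: 19 8,8'-bis(triethylsilyl) ether of the target dimer (C3–C13' bond; 3R in unit A; 3'S and 11'R in unit B)
Conditions: 4CzIPN (2 mol %), PPh3 (0.3 equiv per 18, slow addition), 2,4,6-collidine (0.3 equiv), degassed MeCN, 0.3 M, 450 nm LEDs, rt; stopped near one third conversion, 18 recovered and recycled
Reagents that add atoms: none
Why: Proposed new method: a photoredox phosphoranyl-radical dehydroxylative Giese homodimerization in which excited 4CzIPN oxidizes PPh3 to its radical cation, the only free hydroxyl of a first molecule of 18 (C3–OH) adds to phosphorus, and β-scission of the phosphoranyl radical gives Ph3PO and the C3–C4–C5 allyl radical with the C4=C5 Z geometry kept; this radical attacks the C13 methylene of a second molecule of 18 through its less hindered C3 terminus on the exo face the oxygen had occupied (3R, net retention), and the C11' radical is then reduced by the photocatalyst radical anion and protonated so that C13' lies trans to C8' (11'R, the all-trans lactone); the closest known chemistry is the phosphine/photoredox deoxygenation of benzylic alcohols and carboxylic acids through phosphoranyl radicals and the Giese addition of alkyl radicals to α-methylene lactones, but allylic C–O scission coupled to C–C bond formation between two such macrocycles has not been shown.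

Step 13
Reactants: 19 8,8'-bis(triethylsilyl) ether of the target dimer
Product: 20 target CNP0307352.3
Conditions: HF·pyridine, pyridine/THF, 0 °C to rt
Reagents that add atoms: none
Why: Fluoride cleavage of both triethylsilyl ethers under buffered, weakly acidic conditions avoids alkoxides and therefore translactonization or conjugate addition, and leaves all stereocentres intact.

**Compound list**
1 | (R)-5-(hydroxymethyl)dihydrofuran-2(3H)-one | OC[C@H]1CCC(=O)O1 | starting material
2 | (R)-5-oxotetrahydrofuran-2-carbaldehyde | O=C[C@H]1CCC(=O)O1 | intermediate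
3 | (R)-5-[(Z)-2-iodoprop-1-en-1-yl]dihydrofuran-2(3H)-one | I/C(C)=C\[C@H]1CCC(=O)O1 | intermediate
4 | (5R)-5-[(Z)-2-iodoprop-1-en-1-yl]-3-(phenylselanyl)dihydrofuran-2(3H)-one (C11 epimers) | I/C(C)=C\[C@H]1CC([Se]c2ccccc2)C(=O)O1 | intermediate
5 | (5R)-3-(hydroxymethyl)-5-[(Z)-2-iodoprop-1-en-1-yl]-3-(phenylselanyl)dihydrofuran-2(3H)-one | I/C(C)=C\[C@H]1CC(CO)([Se]c2ccccc2)C(=O)O1 | intermediate
6 | Se-oxide of 5 | I/C(C)=C\[C@H]1CC(CO)([Se](=O)c2ccccc2)C(=O)O1 | intermediate
7 | (R)-3-(hydroxymethyl)-5-[(Z)-2-iodoprop-1-en-1-yl]furan-2(5H)-one | I/C(C)=C\[C@H]1C=C(CO)C(=O)O1 | intermediate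
8 | (R)-3-(bromomethyl)-5-[(Z)-2-iodoprop-1-en-1-yl]furan-2(5H)-one | I/C(C)=C\[C@H]1C=C(CBr)C(=O)O1 | intermediate
9 | neryl acetate, (Z)-3,7-dimethylocta-2,6-dien-1-yl acetate | CC(C)=CCC/C(C)=C\COC(C)=O | starting material
10 | (Z)-3-methyl-6-oxohex-2-en-1-yl acetate | O=CCC/C(C)=C\COC(C)=O | intermediate
11 | (Z)-6,6-dimethoxy-3-methylhex-2-en-1-yl acetate | COC(OC)CC/C(C)=C\COC(C)=O | intermediate
12 | (Z)-6,6-dimethoxy-3-methylhex-2-en-1-ol | COC(OC)CC/C(C)=C\CO | intermediate
13 | (Z)-6,6-dimethoxy-3-methylhex-2-enal | COC(OC)CC/C(C)=C\C=O | intermediate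
14 | (4S,5R)-4-[(1R,2Z)-1-hydroxy-6,6-dimethoxy-3-methylhex-2-en-1-yl]-5-[(Z)-2-iodoprop-1-en-1-yl]-3-methylidenedihydrofuran-2(3H)-one | C=C1C(=O)O[C@@H](/C=C(/C)I)[C@@H]1[C@H](O)/C=C(/C)CCC(OC)OC | intermediate
15 | (4R,5R)-4-[(1R,2Z)-6,6-dimethoxy-3-methyl-1-(triethylsilyloxy)hex-2-en-1-yl]-5-[(Z)-2-iodoprop-1-en-1-yl]-3-methylidenedihydrofuran-2(3H)-one | C=C1C(=O)O[C@@H](/C=C(/C)I)[C@@H]1[C@H](O[Si](CC)(CC)CC)/C=C(/C)CCC(OC)OC | intermediate
16 | 15 with one acetal methoxy group replaced by N-bound 2,4,6-trimethylpyridinium; triflate salt; acetal-carbon epimers | C=C1C(=O)O[C@@H](/C=C(/C)I)[C@@H]1[C@H](O[Si](CC)(CC)CC)/C=C(/C)CCC(OC)[n+]1c(C)cc(C)cc1C.[O-]S(=O)(=O)C(F)(F)F | intermediate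
17 | (4R,5R)-5-[(Z)-2-iodoprop-1-en-1-yl]-3-methylidene-4-[(1R,2Z)-3-methyl-6-oxo-1-(triethylsilyloxy)hex-2-en-1-yl]dihydrofuran-2(3H)-one | C=C1C(=O)O[C@@H](/C=C(/C)I)[C@@H]1[C@H](O[Si](CC)(CC)CC)/C=C(/C)CCC=O | intermediate
18 | (3S,4Z,6S,7R,8R,9Z)-3-hydroxy-8-(triethylsilyloxy)germacra-4,9,11(13)-trien-12,6-olide | C=C1C(=O)O[C@H]2/C=C(/C)[C@@H](O)CC/C(C)=C\[C@@H](O[Si](CC)(CC)CC)[C@H]12 | intermediate
19 | C3–C13' dimer; unit A = (3R,4Z,6S,7R,8R,9Z)-8-(triethylsilyloxy)germacra-4,9,11(13)-trien-12,6-olid-3-yl; unit B = (3'S,4'Z,6'S,7'R,8'R,9'Z,11'R)-3'-hydroxy-8'-(triethylsilyloxy)germacra-4',9'-dien-12',6'-olide carrying unit A on C13' | C=C1C(=O)O[C@H]2/C=C(/C)[C@@H](C[C@H]3C(=O)O[C@H]4/C=C(/C)[C@@H](O)CC/C(C)=C\[C@@H](O[Si](CC)(CC)CC)[C@@H]43)CC/C(C)=C\[C@@H](O[Si](CC)(CC)CC)[C@H]12 | intermediate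
20 | CNP0307352.3; unit A = (3R,4Z,6S,7S,8R,9Z)-8-hydroxygermacra-4,9,11(13)-trien-12,6-olid-3-yl on C13' of unit B = (3'S,4'Z,6'S,7'S,8'R,9'Z,11'R)-3',8'-dihydroxygermacra-4',9'-dien-12',6'-olide | C=C1C(=O)O[C@H]2/C=C(/C)[C@@H](C[C@H]3C(=O)O[C@H]4/C=C(/C)[C@@H](O)CC/C(C)=C\[C@@H](O)[C@@H]43)CC/C(C)=C\[C@@H](O)[C@H]12 | target

**Totals**
Total step count: 13 (steps 1–5 make the butenolide, steps 6–8 the enal, steps 9–13 join them and finish).
Longest linear sequence: 10 steps (1, 2, 3, 4, 5, 9, 10, 11, 12, 13) from compound 1.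

**Three steps most likely to fail, each with one fallback**

The Barbier allylation (step 9) creates two stereocentres at once with a base- and acid-labile Z-enal, and zinc in water may favour the 7,8-syn adduct. The fallback keeps the coupling but sets C8 by invertive substitution instead of by the C–C bond formation. It sets out from 8 and 13, whose coupling then gives mainly the C8 epimer of 14 F1. Mitsunobu reaction of this alcohol (HCO2H, PPh3, DIAD, THF, 0 °C) gives with inversion the O-formyl derivative of 14 F2. Mild methanolysis (KHCO3, MeOH/H2O, 0 °C) comes back to the route at 14.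

The macrocyclization (step 11) has to close the ten-membered ring and set C3, and the facial preference of the aldehyde is an argument from conformation, not a certainty. The fallback sets out from 17. If the ring closes to the wrong carbinol, the 3-epimer of 18 F3 is inverted by Mitsunobu reaction (HCO2H, PPh3, DIAD) to the 3-O-formyl derivative of 18 F4. KHCO3 in MeOH/H2O at 0 °C then cleaves the formate and comes back to the route at 18. Since the C3 centre of the donor is erased in step 12, only the material used as acceptor needs this correction.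

The photochemical dimerization (step 12) is the proposed new step. Its risks are attack through C5 instead of C3, attack on the endo face, allyl radical homocoupling, and statistical oligomer formation, since 19 still carries one hydroxyl and one methylene lactone (hence the low conversion with recycling). The fallback uses known halide-based radical chemistry and sets out from 18. Appel bromination (CBr4, PPh3, 2,6-lutidine, CH2Cl2, −20 °C) gives the allylic bromide of 18 F5, as a mixture of C3 epimers and any transposed C5 bromide, all of which lead to the same allyl radical. Slow addition of F5 to 18 (3 equiv) with (Me3Si)3SiH and AIBN in benzene at 80 °C (tin-free Giese addition; excess 18 recovered) comes back to the route at 19.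

**Further compounds**
F1 | step 9 | C8 epimer of 14, (4S,5R)-4-[(1S,2Z)-1-hydroxy-6,6-dimethoxy-3-methylhex-2-en-1-yl]-5-[(Z)-2-iodoprop-1-en-1-yl]-3-methylidenedihydrofuran-2(3H)-one | C=C1C(=O)O[C@@H](/C=C(/C)I)[C@@H]1[C@@H](O)/C=C(/C)CCC(OC)OC
F2 | step 9 | O-formyl derivative of 14 (C8 formate, 8R) | C=C1C(=O)O[C@@H](/C=C(/C)I)[C@@H]1[C@H](OC=O)/C=C(/C)CCC(OC)OC
F3 | step 11 | 3-epimer of 18, (3R)-3-hydroxy-8-(triethylsilyloxy)germacra-4Z,9Z,11(13)-trien-12,6-olide | C=C1C(=O)O[C@H]2/C=C(/C)[C@H](O)CC/C(C)=C\[C@@H](O[Si](CC)(CC)CC)[C@H]12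
F4 | step 11 | 3-O-formyl derivative of 18 (3S) | C=C1C(=O)O[C@H]2/C=C(/C)[C@@H](OC=O)CC/C(C)=C\[C@@H](O[Si](CC)(CC)CC)[C@H]12
F5 | step 12 | allylic bromide of 18, 3-bromo-8-(triethylsilyloxy)germacra-4Z,9Z,11(13)-trien-12,6-olide (C3 epimers) | C=C1C(=O)O[C@H]2/C=C(/C)C(Br)CC/C(C)=C\[C@@H](O[Si](CC)(CC)CC)[C@H]12
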